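Everything rests on cutting the O–C13 bond of the spiro tetrahydrofuran (ring C). C13 is a fully substituted ether carbon whose two arms, C14–C15 and C16 (the future lactone ring D), are exactly the vinyl and hydroxymethyl groups that opening of a 2-vinyloxirane leaves behind. Because C8 and C10, the ring neighbours of C9, are nearly equivalent, the decalin cannot bias C13 and a catalyst must. One palladium-catalysed dynamic kinetic asymmetric cycloetherification therefore converts both C13 epimers of a vinyl epoxide into one spiro ether, closing ring C and fixing C13. Its precursor is a cis-fused 6-silyloxy decalin bearing the axial tertiary C9 hydroxyl and a 2-(2-vinyloxiran-2-yl)ethyl chain.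

Key step: step 11

Assumption (structure): the target SMILES is taken literally, which means a cis-fused decalin (5S,10R); labdane numbering is used, and α denotes the face that carries the C10 methyl group, H-5, the 6-oxygen, the C8 methyl group and the 9-oxygen (C11 is β).
Assumption (catalysts): the antipodes named in steps 1 and 11 are those expected from the usual stereochemical models; if either sense proves opposite, the mirror-image catalyst is used and nothing else changes.
Remark: compound 15 stands for the mixture of both C13 epimers of the vinyl epoxide, which is made and used without separation; the 13S epimer is drawn.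

Step 1
Reactants: 1 2,6-dimethyl-1,4-benzoquinone; 2 4-methylpenta-1,3-diene
Product: 3 (4aS,8aR)-2,5,5,8a-tetramethyl-4a,5,8,8a-tetrahydronaphthalene-1,4-dione (cis-fused enedione; labdane 5S,10R)
Conditions: (S)-3,3-diphenyl-1-(2-methylphenyl)tetrahydropyrrolo[1,2-c][1,3,2]oxazaborole protonated with HNTf2 (20 mol %), 2 (5 equiv), CH2Cl2, −78 → −20 °C
Reagents that add atoms: none
Why: A Lewis-acid-catalysed enantioselective Diels–Alder reaction should proceed because the cationic boron catalyst binds the unhindered carbonyl between the two CH positions of 1, so that the CH2 terminus of 2 bonds first to the methyl-bearing β-carbon (future C10) and the CMe2 terminus to the CH α-carbon (future C5), which avoids vicinal quaternary carbons, gives the cis ring fusion by suprafacial addition and sets the absolute configuration through the quinone face that the catalyst leaves open.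

Step 2
Reactants: 3 cis-fused enedione
Product: 4 (4R,4aS,8aR)-4-hydroxy-2,5,5,8a-tetramethyl-4a,5,8,8a-tetrahydronaphthalen-1(4H)-one (6β-hydroxy enone, hydroxyl trans to H-5; labdane 5S,6R,10R)
Conditions: NaBH4, CeCl3·7H2O, MeOH, −78 °C
Reagents that add atoms: none
Why: Luche 1,2-reduction attacks the less hindered C6 carbonyl (C9 is flanked by the quaternary C10) from the convex α face of the folded cis-fused enedione, so the new hydroxyl lies on the β face, which is the C6 epimer of what the target needs and is inverted in step 3.

Step 3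
Reactants: 4 6β-hydroxy enone
Product: 5 4-nitrobenzoate of the 6α-alcohol 6 (labdane 5S,6S,10R)
Conditions: 4-O2NC6H4CO2H, PPh3, DIAD, THF, 0 °C → rt
Reagents that add atoms: 4-nitrobenzoic acid, O=C(O)c1ccc(cc1)[N+](=O)[O-]
Why: Mitsunobu esterification displaces the activated allylic 6β-oxygen by 4-nitrobenzoate in an SN2 reaction from the open α face, which inverts C6 to the required 6α configuration (oxygen cis to H-5 and trans to the bulky C4).

Step 4
Reactants: 5 6α-(4-nitrobenzoate)
Product: 6 (4S,4aS,8aR)-4-hydroxy-2,5,5,8a-tetramethyl-4a,5,8,8a-tetrahydronaphthalen-1(4H)-one (6α-hydroxy enone)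
Conditions: K2CO3 (cat.), MeOH, 0 °C
Reagents that add atoms: none
Why: Base-catalysed transesterification (methanolysis) of the activated aryl ester frees the 6α-alcohol without touching any stereocenter.

Step 5
Reactants: 6 6α-hydroxy enone
Product: 7 (4S,4aS,8aR)-4-[(tert-butyldimethylsilyl)oxy]-2,5,5,8a-tetramethyl-4a,5,8,8a-tetrahydronaphthalen-1(4H)-one
Conditions: TBSCl, imidazole, DMF, rt
Reagents that add atoms: tert-butyldimethylsilyl chloride, CC(C)(C)[Si](C)(C)Cl
Why: Silylation of the secondary allylic alcohol with a silyl chloride and imidazole gives an ether that withstands the hydrogenation, ylide, peracid and organopotassium steps ahead.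

Step 6
Reactants: 7 6α-silyloxy enone
Product: 9 (2R,4S,4aS,8aR)-4-[(tert-butyldimethylsilyl)oxy]-2,5,5,8a-tetramethyloctahydronaphthalen-1(2H)-one (cis-fused 9-ketone with 6α-OTBS and 8α-methyl), via epimeric ketone 8 (not isolated)
Conditions: H2 (1 atm), Pd/C, EtOAc, rt; filter; NaOMe (cat.), MeOH, 40 °C
Reagents that add atoms: none
Why: Heterogeneous catalytic hydrogenation saturates both C=C bonds, and methoxide then equilibrates C8 through the C9 enolate to the 8α-methyl epimer, which is equatorial in the chair that keeps the quaternary C4 equatorial on ring B, whereas an 8β-methyl group would be syn-axial to C1.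

Step 7
Reactants: 9 cis-fused 9-ketone
Product: 10 6α-(tert-butyldimethylsilyloxy)-4,4,8α,10-tetramethyl-9-methylidene-cis-decalin (labdane 5S,6S,8R,10R)
Conditions: Ph3PCH3Br, KOtBu, toluene, 90 °C
Reagents that add atoms: methyltriphenylphosphonium bromide, C[P+](c1ccccc1)(c1ccccc1)c1ccccc1.[Br-]
Why: Wittig methylenation with methylenetriphenylphosphorane at elevated temperature copes with the hindered ketone and introduces C11, and the side chain is not added directly to the carbonyl because a carbon nucleophile would enter from the convex α face and give the C9 epimer.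

Step 8
Reactants: 10 9-methylidene decalin
Product: 11 9α,11-epoxide of 10 (spiro-oxirane with oxygen on the α face; labdane 5S,6S,8R,9R,10R)
Conditions: mCPBA, NaHCO3, CH2Cl2, 0 °C
Reagents that add atoms: meta-chloroperoxybenzoic acid, OOC(=O)c1cccc(Cl)c1
Why: Prilezhaev epoxidation of the exocyclic alkene occurs from the α face, which is the axial direction at C9 and the side away from the axial C1 methylene on C10, so that the oxirane oxygen becomes the axial 9α-oxygen and C11 is equatorial (β) as in the target.

Step 9
Reactants: 11 9α,11-epoxide; 12 isoprene (2-methylbuta-1,3-diene)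
Product: 14 6α-(tert-butyldimethylsilyloxy)-9α-hydroxy-9β-(3-methylidenepent-4-en-1-yl)-4,4,8α,10-tetramethyl-cis-decalin (labdane 5S,6S,8R,9R,10R), via isoprenylpotassium 13 (not isolated)
Conditions: 12 (4 equiv), LiN(iPr)2, KOtBu, THF, −78 °C; then 11, −78 → 0 °C; aq NH4Cl
Reagents that add atoms: none
Why: Deprotonation of the methyl group of 12 by the mixed lithium–potassium amide base gives the 2-vinylallyl anion 13, whose two CH2 termini are equivalent, and this opens the 2,2-disubstituted oxirane by SN2 attack at its CH2 carbon (C11), forming C11–C12 without touching C9.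

Step 10
Reactants: 14 9α-hydroxy diene
Product: 15 vinyl epoxide 6α-(tert-butyldimethylsilyloxy)-9α-hydroxy-9β-[2-(2-vinyloxiran-2-yl)ethyl]-4,4,8α,10-tetramethyl-cis-decalin, obtained as the unseparated mixture of both C13 epimers (the 13S epimer is drawn)
Conditions: DMDO (1.05 equiv), acetone, −20 °C
Reagents that add atoms: dimethyldioxirane, CC1(C)OO1
Why: Dioxirane epoxidation under neutral conditions takes the more electron-rich 1,1-disubstituted double bond of the 2-substituted butadiene and avoids acid that would let the C9 hydroxyl open the epoxide prematurely, and no facial control is needed because both C13 epimers are used.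

Step 11
Reactants: 15 vinyl epoxide (mixture of both C13 epimers)
Product: 16 spiro tetrahydrofuran with vinyl (C14=C15) and hydroxymethyl (C16) on C13, 6α-OTBS (labdane 5S,6S,8R,9R,10R,13R)
Conditions: Pd2(dba)3·CHCl3 (2.5 mol %), (S,S)-N,N′-(cyclohexane-1,2-diyl)bis[2-(diphenylphosphino)benzamide] (7.5 mol %), BEt3 (10 mol %), CH2Cl2, rt
Reagents that add atoms: none
Why: Zerovalent palladium bound to the chiral bis-phosphine ionises the allylic C13–O bond of either epoxide epimer with inversion, giving diastereomeric π-allyl complexes over C13–C14–C15 that carry the C16 alkoxide (held as a borate by BEt3) and that exchange the metal between the two allyl faces through the σ-complex at the unsubstituted terminus C15. The closest known reactions are the palladium-catalysed dynamic kinetic asymmetric addition of alcohols to racemic 2-vinyloxiranes with a borane co-catalyst and the palladium-catalysed cyclisation of hydroxy vinyl epoxides to 2-vinyltetrahydrofurans, of which a tertiary hydroxyl nucleophile is an extension. Ring C closes by 5-exo attack of the C9 oxygen, anti to palladium, on the internal allyl terminus C13, which forms the O–C13 bond and leaves vinyl and hydroxymethyl groups on C13. The configuration of C13 (R) is dictated by the chiral pocket of the ligand, which lets only one of the two equilibrating complexes cyclise quickly, so that the 13R epoxide can reach 16 by direct double inversion and the 13S epoxide after face exchange, while the substrate has little say because C8 and C10 offer C13 nearly the same surroundings. The step needs attack at C13 and not at C15, which is secured by the five- versus seven-membered ring and by the alkoxide–boron tether, and it needs allyl-face exchange to outrun ring closure, which the sluggish hindered tertiary hydroxyl makes likely. C9 keeps its configuration because its C–O bond is never broken.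

Step 12
Reactants: 16 spiro tetrahydrofuran
Product: 18 C16 carboxylic acid (13-carboxy-13-vinyl spiro ether with 6α-OTBS; 13R), via aldehyde 17 (not isolated)
Conditions: TEMPO (10 mol %), PhI(OAc)2 (2.2 equiv), MeCN–H2O, rt
Reagents that add atoms: water, O
Why: Nitroxyl-catalysed oxidation with the hypervalent iodine co-oxidant takes the primary C16 alcohol through aldehyde 17 and its hydrate to the acid while the alkene, the ethers and the silyl ether are inert, and C13, having no hydrogen, cannot epimerise.

Step 13
Reactants: 18 C16 carboxylic acid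
Product: 21 6α-(tert-butyldimethylsilyloxy)-9α,13-epoxy-labdan-16,15-olide with cis-fused decalin (5S,6S,8R,9R,10R,13R), via bis-boryl adduct 19 (not isolated), via hydroxy acid 20 (not isolated)
Conditions: 9-BBN (3 equiv), THF, 0 °C → rt; NaOH, H2O2, 0 °C; then 1 M HCl to pH 2, rt
Reagents that add atoms: hydrogen peroxide, OO
Why: Hydroboration with 9-BBN adds boron to the terminal carbon C15 of the vinyl group after the first equivalent has capped the acid as an acyloxyborane (which 9-BBN reduces only slowly), alkaline peroxide oxidises the C–B bond, and acidification lets γ-hydroxy acid 20 close to the five-membered lactone (ring D).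

Step 14
Reactants: 21 6α-OTBS spiro lactone
Product: 22 6α-hydroxy-9α,13-epoxy-labdan-16,15-olide with cis-fused decalin (5S,6S,8R,9R,10R,13R)
Conditions: HF·pyridine, THF, 0 °C → rt
Reagents that add atoms: none
Why: Fluoride cleaves the Si–O bond of the silyl ether under mildly acidic conditions that leave the lactone and the spiro ether untouched.

Step 15
Reactants: 22 6α-hydroxy spiro lactone
Product: 23 target, (5S,6S,8R,9R,10R,13R)-6-acetoxy-9,13-epoxy-labdan-16,15-olide with cis-fused decalin (CNP0081177.1)
Conditions: Ac2O, DMAP, pyridine, rt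
Reagents that add atoms: acetic anhydride, CC(=O)OC(C)=O
Why: DMAP-catalysed acylation of the only free hydroxyl, the secondary 6α-alcohol, gives the acetate with retention.

Compound list
1 | 2,6-dimethyl-1,4-benzoquinone | CC1=CC(=O)C=C(C)C1=O | starting material
2 | 4-methylpenta-1,3-diene | CC(C)=CC=C | starting material
3 | (4aS,8aR)-2,5,5,8a-tetramethyl-4a,5,8,8a-tetrahydronaphthalene-1,4-dione | O=C1C=C(C)C(=O)[C@]2(C)CC=CC(C)(C)[C@H]12 | intermediate
4 | (4R,4aS,8aR)-4-hydroxy-2,5,5,8a-tetramethyl-4a,5,8,8a-tetrahydronaphthalen-1(4H)-one (6β-OH) | O[C@@H]1C=C(C)C(=O)[C@]2(C)CC=CC(C)(C)[C@H]12 | intermediate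
5 | 4-nitrobenzoate of 6 (6α-ester) | O=C(O[C@H]1C=C(C)C(=O)[C@]2(C)CC=CC(C)(C)[C@H]12)c1ccc(cc1)[N+](=O)[O-] | intermediate
6 | (4S,4aS,8aR)-4-hydroxy-2,5,5,8a-tetramethyl-4a,5,8,8a-tetrahydronaphthalen-1(4H)-one (6α-OH) | O[C@H]1C=C(C)C(=O)[C@]2(C)CC=CC(C)(C)[C@H]12 | intermediate
7 | tert-butyldimethylsilyl ether of 6 | CC(C)(C)[Si](C)(C)O[C@H]1C=C(C)C(=O)[C@]2(C)CC=CC(C)(C)[C@H]12 | intermediate
8 | (2S,4S,4aS,8aR)-4-[(tert-butyldimethylsilyl)oxy]-2,5,5,8a-tetramethyloctahydronaphthalen-1(2H)-one (8β-methyl epimer of 9) | CC(C)(C)[Si](C)(C)O[C@H]1C[C@H](C)C(=O)[C@]2(C)CCCC(C)(C)[C@H]12 | intermediate (not isolated)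
9 | (2R,4S,4aS,8aR)-4-[(tert-butyldimethylsilyl)oxy]-2,5,5,8a-tetramethyloctahydronaphthalen-1(2H)-one | CC(C)(C)[Si](C)(C)O[C@H]1C[C@@H](C)C(=O)[C@]2(C)CCCC(C)(C)[C@H]12 | intermediate
10 | 9-methylidene compound (5S,6S,8R,10R) | CC(C)(C)[Si](C)(C)O[C@H]1C[C@@H](C)C(=C)[C@]2(C)CCCC(C)(C)[C@H]12 | intermediate
11 | 9α,11-spiro-epoxide (5S,6S,8R,9R,10R) | CC(C)(C)[Si](C)(C)O[C@H]1C[C@@H](C)[C@]3(CO3)[C@]2(C)CCCC(C)(C)[C@H]12 | intermediate
12 | isoprene | CC(=C)C=C | starting material
13 | (2-methylidenebut-3-en-1-yl)potassium | [K+].[CH2-]C(=C)C=C | intermediate (not isolated)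
14 | 9α-hydroxy-9β-(3-methylidenepent-4-en-1-yl) decalin, 6α-OTBS (5S,6S,8R,9R,10R) | CC(C)(C)[Si](C)(C)O[C@H]1C[C@@H](C)[C@](O)(CCC(=C)C=C)[C@]2(C)CCCC(C)(C)[C@H]12 | intermediate
15 | vinyl epoxide, key-step precursor (mixture of both C13 epimers; 13S epimer drawn) | CC(C)(C)[Si](C)(C)O[C@H]1C[C@@H](C)[C@](O)(CC[C@]3(C=C)CO3)[C@]2(C)CCCC(C)(C)[C@H]12 | intermediate
16 | spiro tetrahydrofuran, 13-vinyl-13-hydroxymethyl, 6α-OTBS (5S,6S,8R,9R,10R,13R) | CC(C)(C)[Si](C)(C)O[C@H]1C[C@@H](C)[C@]2(CC[C@](CO)(C=C)O2)[C@]2(C)CCCC(C)(C)[C@H]12 | intermediate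
17 | C16 aldehyde of 16 | CC(C)(C)[Si](C)(C)O[C@H]1C[C@@H](C)[C@]2(CC[C@](C=O)(C=C)O2)[C@]2(C)CCCC(C)(C)[C@H]12 | intermediate (not isolated)
18 | C16 carboxylic acid | CC(C)(C)[Si](C)(C)O[C@H]1C[C@@H](C)[C@]2(CC[C@](C(O)=O)(C=C)O2)[C@]2(C)CCCC(C)(C)[C@H]12 | intermediate
19 | C15-(9-borabicyclononyl) acyloxyborane adduct of 18 (C13 configured as in 18) | CC(C)(C)[Si](C)(C)O[C@H]1C[C@@H](C)[C@]2(CC[C@](C(=O)OB3C4CCCC3CCC4)(CCB3C4CCCC3CCC4)O2)[C@]2(C)CCCC(C)(C)[C@H]12 | intermediate (not isolated)
20 | 15-hydroxy-16-oic acid | CC(C)(C)[Si](C)(C)O[C@H]1C[C@@H](C)[C@]2(CC[C@](C(O)=O)(CCO)O2)[C@]2(C)CCCC(C)(C)[C@H]12 | intermediate (not isolated)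
21 | 6α-OTBS spiro lactone | CC(C)(C)[Si](C)(C)O[C@H]1C[C@@H](C)[C@]2(CC[C@]3(CCOC3=O)O2)[C@]2(C)CCCC(C)(C)[C@H]12 | intermediate
22 | 6α-hydroxy spiro lactone | O[C@H]1C[C@@H](C)[C@]2(CC[C@]3(CCOC3=O)O2)[C@]2(C)CCCC(C)(C)[C@H]12 | intermediate
23 | CNP0081177.1, (5S,6S,8R,9R,10R,13R)-6-acetoxy-9,13-epoxy-labdan-16,15-olide | CC(=O)O[C@H]1C[C@@H](C)[C@]2(CC[C@]3(CCOC3=O)O2)[C@]2(C)CCCC(C)(C)[C@H]12 | target

Total step count: 15. Longest linear sequence: 15 steps (1 → 23; isoprene 12 enters at step 9).

Steps most likely to fail

Step 11. Capture of the π-allyl complex by the hindered tertiary hydroxyl may be slower than loss of a β-hydrogen or a hydride shift, which would isomerise the epoxide to a dienol or an enal. Alternatively the ligand may not fully override the substrate, so that face selection at C13 is poor. The fallback sets out from 15. A catalytic amount of camphorsulfonic acid in CH2Cl2 at −20 °C promotes the known 5-exo cyclisation of a 4,5-epoxy alcohol at its tertiary allylic epoxide carbon. Each epoxide epimer should then give one spiro ether, so 16 is expected together with the 13S spiro tetrahydrofuran F1 as its C13 epimer. The two primary alcohols are separated by chromatography, and the fallback comes back to the route at 16.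

Step 1. The hindered diene may isomerise or oligomerise under the cationic catalyst faster than it adds, or it may add with low enantioselectivity. The fallback sets out from 1 and 2 and uses an uncatalysed cycloaddition under high pressure (about 12 kbar, CH2Cl2, rt), where the orientation is still enforced by the avoidance of vicinal quaternary carbons. This would give 3 as a racemate, that is together with its enantiomer ent-3 F2 in equal amount. Luche reduction as in step 2 then gives 4 together with ent-4 F3 as a racemate. A Mitsunobu reaction with (S)-2-methoxy-2-phenylacetic acid in place of 4-nitrobenzoic acid inverts C6 and gives two diastereomeric esters, the (S)-2-methoxy-2-phenylacetate of 6 F4 and the (S)-2-methoxy-2-phenylacetate of ent-6 F5 in equal amounts. These are separated by chromatography or crystallisation, and methanolysis of F4 as in step 4 returns to the route at 6.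

Step 3. Elimination towards a dienone, or failure of the crowded alkoxyphosphonium ion to undergo displacement, would stop the inversion at C6. The fallback sets out from 3 and sets C6 by reduction under equilibrating conditions instead of by substitution. Hydrogenation (H2, Pd/C, EtOAc) gives the saturated cis-fused dione F6 under neutral conditions that leave C5 untouched. Dissolving-metal reduction (Li, NH3, THF, tBuOH, −78 °C) is expected to give the equatorial 6α-alcohol, and the proton source keeps enolisation towards C5 slow. Its product is the 6α,9-diol F7 whose C9 carbinol may have either configuration. Silylation of the less hindered C6 hydroxyl (TBSCl, imidazole, DMF) gives the 6-mono-TBS ether F8 as the main product. Dess–Martin oxidation of the C9 carbinol followed by equilibration of C8 with NaOMe in MeOH returns to the route at 9.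

Further compounds
F1 | step 11 | 13-epi-16 (13S spiro tetrahydrofuran) | CC(C)(C)[Si](C)(C)O[C@H]1C[C@@H](C)[C@]2(CC[C@@](CO)(C=C)O2)[C@]2(C)CCCC(C)(C)[C@H]12
F2 | step 1 | ent-3, (4aR,8aS)-2,5,5,8a-tetramethyl-4a,5,8,8a-tetrahydronaphthalene-1,4-dione | O=C1C=C(C)C(=O)[C@@]2(C)CC=CC(C)(C)[C@@H]12
F3 | step 1 | ent-4, (4S,4aR,8aS)-4-hydroxy enone | O[C@H]1C=C(C)C(=O)[C@@]2(C)CC=CC(C)(C)[C@@H]12
F4 | step 1 | (S)-2-methoxy-2-phenylacetate of 6 | CO[C@H](C(=O)O[C@H]1C=C(C)C(=O)[C@]2(C)CC=CC(C)(C)[C@H]12)c1ccccc1
F5 | step 1 | (S)-2-methoxy-2-phenylacetate of ent-6 | CO[C@H](C(=O)O[C@@H]1C=C(C)C(=O)[C@@]2(C)CC=CC(C)(C)[C@@H]12)c1ccccc1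
F6 | step 3 | saturated cis-fused 6,9-dione (8α-methyl drawn) | O=C1C[C@@H](C)C(=O)[C@]2(C)CCCC(C)(C)[C@H]12
F7 | step 3 | 6α,9-diol (C9 undefined) | O[C@H]1C[C@@H](C)C(O)[C@]2(C)CCCC(C)(C)[C@H]12
F8 | step 3 | 6α-OTBS 9-ol (C9 undefined) | CC(C)(C)[Si](C)(C)O[C@H]1C[C@@H](C)C(O)[C@]2(C)CCCC(C)(C)[C@H]12
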